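Ring C is opened at C4–C3 and O1–C8a, which divides the isoflavan into a ring A 1,3-bis-electrophile and a ring B C,O-bis-nucleophile. The key step exploits that C8a of ring A lies between the formyl-bearing C8 and the C4a–C4 arm. In 3-(chloromethyl)-2-fluoro-4,6-dimethoxybenzaldehyde the benzylic halide is C4 and the formyl-activated C–F is C8a. The enolate of a ring B arylacetaldehyde is alkylated at carbon and then arylated at oxygen in one pot, giving the complete isoflav-2-ene. Asymmetric hydrogenation then sets C3, directed lithiation adds the prenyl group, and chelation to the 8-formyl group frees only the 7-hydroxyl.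

Key step: step 6

Remark: chroman numbering is used throughout (O1, C2, C3, C4, C4a, C5 to C8, C8a; ring B primed). The target is the 3R enantiomer.
Assumption: the ligand antipode that gives 3R in step 7 is identified in a test hydrogenation; both antipodes of the ligand are available.

Step 1
Reactants: 1 1-fluoro-3,5-dimethoxybenzene
Product: 2 2-fluoro-4,6-dimethoxybenzaldehyde
Conditions: POCl3, DMF, 0 to 80 °C; then ice-water
Reagents that add atoms: N,N-dimethylformamide CN(C)C=O; water O
Why: Vilsmeier–Haack formylation should enter para to one methoxy group and ortho to the other, beside the small fluorine, rather than at the crowded carbon between the two methoxy groups, as is usual for 5-substituted 1,3-dimethoxybenzenes.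

Step 2
Reactants: 2 2-fluoro-4,6-dimethoxybenzaldehyde
Product: 3 3-(chloromethyl)-2-fluoro-4,6-dimethoxybenzaldehyde
Conditions: (CH2O)n, conc. aq HCl, ZnCl2 (cat.), AcOH, 50 °C
Reagents that add atoms: formaldehyde (as paraformaldehyde) C=O; hydrogen chloride Cl
Why: Blanc chloromethylation should follow the same preference as step 1 (C3 is para to the 6-methoxy and ortho to the 4-methoxy group, C5 is the hindered ortho,ortho site), and the formyl and fluoro groups temper the benzylic chloride enough for it to be handled.

Step 3
Reactants: 4 2,4-dihydroxybenzaldehyde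
Product: 5 2,4-bis(methoxymethoxy)benzaldehyde
Conditions: MOMCl (3 equiv), i-Pr2NEt, CH2Cl2, 0 °C to reflux
Reagents that add atoms: chloromethyl methyl ether COCCl
Why: O-alkylation of both phenols (Williamson-type acetal ether formation) should go to completion with excess reagent and heat, which the hydrogen-bonded 2-hydroxyl needs.

Step 4
Reactants: 5 2,4-bis(methoxymethoxy)benzaldehyde
Product: 6 rac-2-[2,4-bis(methoxymethoxy)phenyl]oxirane
Conditions: Me3SI, NaH, DMSO–THF, 0 °C to rt
Reagents that add atoms: trimethylsulfonium iodide C[S+](C)C.[I-]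
Why: Corey–Chaykovsky epoxidation transfers one methylene to the aldehyde; the new stereocentre forms racemic and is removed in step 5.

Step 5
Reactants: 6 rac-2-[2,4-bis(methoxymethoxy)phenyl]oxirane
Product: 7 [2,4-bis(methoxymethoxy)phenyl]acetaldehyde
Conditions: InCl3 (10 mol %), THF, rt; used without storage
Reagents that add atoms: none
Why: Meinwald rearrangement should be very easy here because the 2,4-dioxygenated ring stabilises the benzylic cation that precedes the 1,2-hydride shift, so a mild Lewis acid that spares the MOM acetals is enough.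

Step 6
Reactants: 3 3-(chloromethyl)-2-fluoro-4,6-dimethoxybenzaldehyde; 7 [2,4-bis(methoxymethoxy)phenyl]acetaldehyde
Product: 9 3-[2,4-bis(methoxymethoxy)phenyl]-5,7-dimethoxy-4H-chromene-8-carbaldehyde, via open-chain dialdehyde 8 (not isolated)
Conditions: Cs2CO3 (2.5 equiv), NaI (10 mol %), DMF (0.05 M), slow addition of 7 at 0 °C, then 70 °C
Reagents that add atoms: none
Why: Cs2CO3 enolises 7 and the soft enolate carbon (C3) displaces the benzylic halide of 3 (iodide relay, SN2) to give 8, whose more acidic α-aryl C–H is enolised again so that the enolate oxygen (O1) adds to C8a and expels fluoride through a Meisenheimer anion whose charge rests on the ortho formyl group at C8. The closest known reaction type is the tandem SN2–SNAr annulation of activated 2-fluorobenzyl halides with active methylene carbonyl compounds to 4H-chromenes. Ring C closes as a six-membered ring by 6-exo-trig addition–elimination at C8a; attack by the enolate carbon would need a four-membered ring, so O-arylation is the only cyclisation open to 8. The C3 stereocentre of 8 forms racemic and is erased by the second enolisation, so 9 carries none and C3 is set in step 7. The step needs C- over O-benzylation and alkylation over aldol addition to the formyl groups: the soft benzylic iodide, the doubly ortho-substituted and methoxy-deactivated 8-formyl group and the slow addition of 7 should secure this, and an initial O-arylation would converge on 9 as well, because the aryl enol ether can close through C3 onto the ionisable dimethoxybenzylic halide. The 5- and 7-methoxy groups are meta to C8a and so do not quench the SNAr step.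

Step 7
Reactants: 9 3-[2,4-bis(methoxymethoxy)phenyl]-5,7-dimethoxy-4H-chromene-8-carbaldehyde
Product: 10 (3R)-3-[2,4-bis(methoxymethoxy)phenyl]-5,7-dimethoxychromane-8-carbaldehyde
Conditions: [Ir(cod)(L*)]BArF (2 mol %; L* = 4-tert-butyl-2-[2-(diphenylphosphanyl)phenyl]-4,5-dihydrooxazole or a related chiral N,P ligand, antipode as assumed above), H2 (50 bar), CH2Cl2, rt
Reagents that add atoms: none
Why: Iridium N,P-catalysed asymmetric hydrogenation of a trisubstituted cyclic enol ether, a reaction type established for chromenes, should deliver hydrogen to one face of C3 under control of the chiral ligand, while the formyl group, aryl ethers and MOM acetals stay inert; no other alkene is present, which is why the prenyl group comes later.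

Step 8
Reactants: 10 (3R)-3-[2,4-bis(methoxymethoxy)phenyl]-5,7-dimethoxychromane-8-carbaldehyde
Product: 14 (3R)-3-[2,4-bis(methoxymethoxy)-3-(3-methylbut-2-en-1-yl)phenyl]-5,7-dimethoxychromane-8-carbaldehyde, via lithium amino alkoxide 11 (not isolated), via aryllithium 12 (not isolated), via prenylated amino alkoxide 13 (not isolated)
Conditions: N-methylpiperazine, n-BuLi, THF, −20 °C, then 10; n-BuLi (1.5 equiv), −20 to 0 °C; prenyl bromide, −78 °C to rt; H2O
Reagents that add atoms: prenyl bromide (1-bromo-3-methylbut-2-ene) CC(C)=CCBr
Why: In situ masking of the aldehyde as a lithium α-amino alkoxide, directed ortho-metalation and SN2 allylation should work because H3' between two chelating OMOM groups is the kinetically preferred site (OMOM outranks OMe, so C6 of ring A should stay untouched), water returns the aldehyde, and C3 is not affected.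

Step 9
Reactants: 14 (3R)-3-[2,4-bis(methoxymethoxy)-3-(3-methylbut-2-en-1-yl)phenyl]-5,7-dimethoxychromane-8-carbaldehyde
Product: 15 (3R)-3-[2,4-dihydroxy-3-(3-methylbut-2-en-1-yl)phenyl]-5,7-dimethoxychromane-8-carbaldehyde
Conditions: conc. HCl (cat.), MeOH, 45 °C; aqueous work-up
Reagents that add atoms: none
Why: Acid-catalysed acetal exchange removes both MOM groups under conditions commonly used for ortho-prenylated phenols, mild enough that the prenyl group should not cyclise onto a neighbouring hydroxyl, and any dimethyl acetal of the aldehyde reverts on aqueous work-up.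

Step 10
Reactants: 15 (3R)-3-[2,4-dihydroxy-3-(3-methylbut-2-en-1-yl)phenyl]-5,7-dimethoxychromane-8-carbaldehyde
Product: 16 (3R)-3-[2,4-dihydroxy-3-(3-methylbut-2-en-1-yl)phenyl]-7-hydroxy-5-methoxychromane-8-carbaldehyde
Conditions: MgI2·OEt2 (4 equiv), THF, reflux; then dilute aq HCl
Reagents that add atoms: none
Why: Chelation-controlled aryl methyl ether cleavage should be selective because magnesium binds the formyl oxygen and the 7-methoxy oxygen in a six-membered chelate and iodide removes that methyl by SN2, whereas the 5-methoxy group cannot chelate, C2 next to O1 is a hindered β-branched carbon, and prenyl groups and free phenols tolerate this reagent.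

Compound list
1 | 1-fluoro-3,5-dimethoxybenzene | COc1cc(F)cc(OC)c1 | starting material
2 | 2-fluoro-4,6-dimethoxybenzaldehyde | COc1cc(F)c(C=O)c(OC)c1 | intermediate
3 | 3-(chloromethyl)-2-fluoro-4,6-dimethoxybenzaldehyde | COc1cc(OC)c(C=O)c(F)c1CCl | intermediate
4 | 2,4-dihydroxybenzaldehyde | O=Cc1ccc(O)cc1O | starting material
5 | 2,4-bis(methoxymethoxy)benzaldehyde | O=Cc1ccc(OCOC)cc1OCOC | intermediate
6 | rac-2-[2,4-bis(methoxymethoxy)phenyl]oxirane | COCOc1ccc(C2CO2)c(OCOC)c1 | intermediate
7 | [2,4-bis(methoxymethoxy)phenyl]acetaldehyde | COCOc1ccc(CC=O)c(OCOC)c1 | intermediate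
8 | rac-3-{2-[2,4-bis(methoxymethoxy)phenyl]-3-oxopropyl}-2-fluoro-4,6-dimethoxybenzaldehyde (not isolated) | COc1cc(OC)c(C=O)c(F)c1CC(C=O)c1ccc(OCOC)cc1OCOC | intermediate
9 | 3-[2,4-bis(methoxymethoxy)phenyl]-5,7-dimethoxy-4H-chromene-8-carbaldehyde | COc1cc(OC)c(C=O)c2c1CC(c1ccc(OCOC)cc1OCOC)=CO2 | intermediate
10 | (3R)-3-[2,4-bis(methoxymethoxy)phenyl]-5,7-dimethoxychromane-8-carbaldehyde | COc1cc(OC)c(C=O)c2c1C[C@H](c1ccc(OCOC)cc1OCOC)CO2 | intermediate
11 | lithium alkoxide from addition of lithium 4-methylpiperazin-1-ide to the formyl group of 10, carbinol carbon unassigned (not isolated) | COc1cc(OC)c(C(O[Li])N3CCN(C)CC3)c2c1C[C@H](c1ccc(OCOC)cc1OCOC)CO2 | intermediate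
12 | 3'-lithio derivative of 11 (not isolated) | COc1cc(OC)c(C(O[Li])N3CCN(C)CC3)c2c1C[C@H](c1ccc(OCOC)c([Li])c1OCOC)CO2 | intermediate
13 | 3'-prenyl derivative of 11 (not isolated) | COc1cc(OC)c(C(O[Li])N3CCN(C)CC3)c2c1C[C@H](c1ccc(OCOC)c(CC=C(C)C)c1OCOC)CO2 | intermediate
14 | (3R)-3-[2,4-bis(methoxymethoxy)-3-(3-methylbut-2-en-1-yl)phenyl]-5,7-dimethoxychromane-8-carbaldehyde | COc1cc(OC)c(C=O)c2c1C[C@H](c1ccc(OCOC)c(CC=C(C)C)c1OCOC)CO2 | intermediate
15 | (3R)-3-[2,4-dihydroxy-3-(3-methylbut-2-en-1-yl)phenyl]-5,7-dimethoxychromane-8-carbaldehyde | COc1cc(OC)c(C=O)c2c1C[C@H](c1ccc(O)c(CC=C(C)C)c1O)CO2 | intermediate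
16 | (3R)-3-[2,4-dihydroxy-3-(3-methylbut-2-en-1-yl)phenyl]-7-hydroxy-5-methoxychromane-8-carbaldehyde | COc1cc(O)c(C=O)c2c1C[C@H](c1ccc(O)c(CC=C(C)C)c1O)CO2 | target

Total step count: 10
Longest linear sequence: 8 steps (steps 3 to 10, from 4)

Steps most likely to fail

Step 6. The enolate may be benzylated at oxygen, 7 may condense with itself, or 8 may be benzylated a second time before ring C closes. The fallback separates the two bond formations and uses a neutral carbon nucleophile.
- It sets out from 7 and 3. Condensation of 7 with morpholine gives 4-{(E)-2-[2,4-bis(methoxymethoxy)phenyl]ethenyl}morpholine F1.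
- Stork enamine alkylation of F1 with 3 in MeCN gives the C-benzylated morpholinium chloride F2.
- Buffered aqueous hydrolysis of F2 gives 8, now isolated.
- Cs2CO3 in DMSO then closes ring C by SNAr, and the route is rejoined at 9.

Step 8. Butyllithium may add to an incompletely masked formyl group, or lithiation may compete at C6 of ring A. The fallback replaces the transient mask by an isolated acetal that places no amine ligand next to ring A.
- It sets out from 10. Ethylene glycol, HC(OEt)3 and pyridinium tosylate give the 8-(1,3-dioxolan-2-yl) isoflavan F4.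
- t-BuLi in Et2O at −78 °C, a medium in which OMOM groups dominate the choice of site, gives the 3'-lithio acetal F5.
- Prenyl bromide converts F5 into the 3'-prenyl acetal F6.
- Under the conditions of step 9, F6 loses the dioxolane and both MOM groups at once, and the route is rejoined at 15.

Step 7. Facial selectivity may be poor on the 3-aryl enol ether with its ortho-substituted ring B, or the acidic iridium hydrides may erode the MOM groups. The fallback changes the substrate to the alkene isomer for which this hydrogenation is best established.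
- It sets out from 9. KOt-Bu in DMSO moves the double bond into conjugation with both arenes and gives 3-[2,4-bis(methoxymethoxy)phenyl]-5,7-dimethoxy-2H-chromene-8-carbaldehyde F3.
- Iridium N,P-catalysed asymmetric hydrogenation of this 3-aryl-2H-chromene, a direct entry to isoflavans, rejoins the route at 10.

Further compounds
F1 | step 6 | 4-{(E)-2-[2,4-bis(methoxymethoxy)phenyl]ethenyl}morpholine | COCOc1ccc(/C=C/N2CCOCC2)c(OCOC)c1
F2 | step 6 | 4-{2-[2,4-bis(methoxymethoxy)phenyl]-3-(2-fluoro-3-formyl-4,6-dimethoxyphenyl)propylidene}morpholin-4-ium chloride (racemic) | COc1cc(OC)c(C=O)c(F)c1CC(C=[N+]1CCOCC1)c1ccc(OCOC)cc1OCOC.[Cl-]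
F3 | step 7 | 3-[2,4-bis(methoxymethoxy)phenyl]-5,7-dimethoxy-2H-chromene-8-carbaldehyde | COc1cc(OC)c(C=O)c2c1C=C(c1ccc(OCOC)cc1OCOC)CO2
F4 | step 8 | (3R)-3-[2,4-bis(methoxymethoxy)phenyl]-8-(1,3-dioxolan-2-yl)-5,7-dimethoxychromane | COc1cc(OC)c(C3OCCO3)c2c1C[C@H](c1ccc(OCOC)cc1OCOC)CO2
F5 | step 8 | 3'-lithio derivative of F4 | COc1cc(OC)c(C3OCCO3)c2c1C[C@H](c1ccc(OCOC)c([Li])c1OCOC)CO2
F6 | step 8 | (3R)-3-[2,4-bis(methoxymethoxy)-3-(3-methylbut-2-en-1-yl)phenyl]-8-(1,3-dioxolan-2-yl)-5,7-dimethoxychromane | COc1cc(OC)c(C3OCCO3)c2c1C[C@H](c1ccc(OCOC)c(CC=C(C)C)c1OCOC)CO2
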